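**Overview**

- Retrosynthesis: the CH2OH group is traced back through the benzylic bromide and the carboxylic acid to a 3-arylphthalide, whose lactone C–O bond stands in for the diarylmethane CH2. The two C–C bonds that ring A makes from its adjacent carbons C1 (to the carboxyl carbon) and C2 (to the ring B methine carbon) are then cut together, leaving an aryne, tert-butyl isocyanide and 3-bromo-4-methoxybenzaldehyde.
- Enabling feature: on ring A the CH2OH carbon (C1) and the CH2Ar carbon (C2) are neighbours, and C2 sits directly next to the catechol oxygen on C3 (then O on C4, Br on C5). This is the pattern left when a nucleophile adds meta and an electrophile ortho to the alkoxy group of a 3-alkoxybenzyne.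
- Forward order: 2,3-dimethoxyphenol is iodinated, brominated and turned into a silyl triflate. The aryne coupling joins the two benzene rings (both bought with their oxygens) and closes a temporary five-membered imino-lactone ring. That ring is hydrolysed to the phthalide and opened by ionic hydrogenation; acid reduction, demethylation and hydrolysis finish the target. No ring of the target is built.
- Stereochemistry: the target has no stereocentre. The single stereocentre of the iminoisobenzofuran and the phthalide is formed racemic and is erased as CH2.

Key step: step 5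

Assumption: the aryne derived from 7 is taken to follow the regiochemistry of 3-methoxybenzyne (carbon nucleophile adds to the aryne carbon remote from the flanking methoxy group), the 5-bromo substituent being too remote to reverse it.

**Route**

Step 1
Reactants: 1 2,3-dimethoxyphenol
Product: 2 6-iodo-2,3-dimethoxyphenol
Conditions: I2 (1.0 equiv), NaHCO3, THF/H2O 1:1, 0 °C to rt
Reagents that add atoms: iodine, II
Why: Electrophilic aromatic iodination of the phenol (via its phenoxide) should go to C6, which is ortho to the hydroxyl and para to the 3-methoxy group and is open, whereas C4 is shielded by the in-plane 3-methoxy group; 3-methoxyphenol is iodinated in the same ortho-to-OH, para-to-OMe sense under these conditions.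

Step 2
Reactants: 2 6-iodo-2,3-dimethoxyphenol
Product: 3 4-bromo-6-iodo-2,3-dimethoxyphenol
Conditions: NBS (1.0 equiv), MeCN, 0 °C
Reagents that add atoms: N-bromosuccinimide, O=C1CCC(=O)N1Br
Why: Electrophilic aromatic bromination with NBS should take C4, para to the free hydroxyl and ortho to the 3-methoxy group, the only strongly activated position left (C5 is meta to the hydroxyl and activated only by the twisted 2-methoxy group), and one equivalent at 0 °C should leave the iodide untouched.

Step 3
Reactants: 3 4-bromo-6-iodo-2,3-dimethoxyphenol
Product: 4 (4-bromo-6-iodo-2,3-dimethoxyphenoxy)trimethylsilane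
Conditions: HMDS, THF, 70 °C; volatiles removed under vacuum, used crude
Reagents that add atoms: hexamethyldisilazane, C[Si](C)(C)N[Si](C)(C)C
Why: O-Silylation of a phenol by hexamethyldisilazane is driven by loss of ammonia and leaves no salt, so the moisture-sensitive aryl silyl ether can be used after simple evaporation.

Step 4
Reactants: 4 (4-bromo-6-iodo-2,3-dimethoxyphenoxy)trimethylsilane
Product: 7 4-bromo-2,3-dimethoxy-6-(trimethylsilyl)phenyl trifluoromethanesulfonate, via aryllithium 5 (not isolated), via lithium silylphenoxide 6 (not isolated)
Conditions: n-BuLi (1.05 equiv), THF, −100 °C to −80 °C; then Tf2O, −100 °C to −78 °C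
Reagents that add atoms: trifluoromethanesulfonic anhydride, O=S(=O)(OS(=O)(=O)C(F)(F)F)C(F)(F)F
Why: Iodine–lithium exchange is far faster than bromine–lithium exchange at −100 °C, the ortho-lithio aryl silyl ether undergoes a 1,3 O-to-C silyl shift (retro-Brook rearrangement) driven by formation of the lithium phenoxide, and this phenoxide is O-triflated in the same flask, the standard entry to 2-(trimethylsilyl)aryl triflates that also serves the closely related 2-methoxy-6-(trimethylsilyl)phenyl triflate.

Step 5
Reactants: 7 4-bromo-2,3-dimethoxy-6-(trimethylsilyl)phenyl trifluoromethanesulfonate; 8 tert-butyl isocyanide; 9 3-bromo-4-methoxybenzaldehyde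
Product: 11 rac-6-bromo-3-(3-bromo-4-methoxyphenyl)-N-tert-butyl-4,5-dimethoxy-3H-isobenzofuran-1-imine, via bromodimethoxybenzyne 10 (not isolated)
Conditions: KF, 18-crown-6, THF, 0 °C to rt
Reagents that add atoms: none
Why: Fluoride attacks the trimethylsilyl group of 7 and the ortho triflate leaves, giving 5-bromo-3,4-dimethoxybenzyne 10; the isocyanide carbon of 8 adds to the aryne carbon remote from the flanking methoxy group, the resulting aryl anion (ortho to that methoxy group) adds to the carbonyl carbon of 9, and the alkoxide closes onto the nitrilium carbon. The closest known reaction is the fluoride-triggered three-component coupling of arynes from 2-(trimethylsilyl)aryl triflates with isocyanides and aldehydes to 1-iminoisobenzofurans, which is regioselective in this sense for 3-methoxybenzyne. The five-membered imino-lactone ring closes by 5-exo-dig attack of the alkoxide oxygen on the nitrilium carbon. The one new stereocentre (C3, the diarylmethine carbon) arises from achiral partners with no controlling element and is therefore racemic, which does not matter because it becomes CH2 in step 7. The step needs the isocyanide to choose the aryne carbon meta to the 3-methoxy group; the inductive pull and angle distortion caused by that group, reinforced by the 4-methoxy group, should secure this against the weak opposing influence of the remote bromine. Both aryl bromides are inert to KF, and a non-enolisable aromatic aldehyde is the electrophile type this coupling accepts.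

Step 6
Reactants: 11 rac-6-bromo-3-(3-bromo-4-methoxyphenyl)-N-tert-butyl-4,5-dimethoxy-3H-isobenzofuran-1-imine
Product: 12 rac-6-bromo-3-(3-bromo-4-methoxyphenyl)-4,5-dimethoxy-3H-isobenzofuran-1-one
Conditions: 1 M aq. HCl, THF, rt
Reagents that add atoms: water, O
Why: Acid hydrolysis of a cyclic imidate: water adds to the protonated C=N carbon and the tetrahedral intermediate expels tert-butylamine as its ammonium salt, leaving the five-membered lactone, while aryl ethers and aryl bromides are inert to dilute acid.

Step 7
Reactants: 12 rac-6-bromo-3-(3-bromo-4-methoxyphenyl)-4,5-dimethoxy-3H-isobenzofuran-1-one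
Product: 13 5-bromo-2-(3-bromo-4-methoxybenzyl)-3,4-dimethoxybenzoic acid
Conditions: Et3SiH (3 equiv), CF3CO2H, 50 °C
Reagents that add atoms: none
Why: Ionic hydrogenation: in trifluoroacetic acid the doubly benzylic lactone C–O bond ionises to a diarylmethyl cation stabilised by the para-methoxy group of ring B and the ortho-methoxy group of ring A, hydride transfer from Et3SiH then gives the diarylmethane and frees the carboxylic acid (a known way of opening 3-arylphthalides to 2-benzylbenzoic acids), aryl bromides are not reduced, and at the acid oxidation level no other C–O bond can ionise.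

Step 8
Reactants: 13 5-bromo-2-(3-bromo-4-methoxybenzyl)-3,4-dimethoxybenzoic acid
Product: 14 5-bromo-2-(3-bromo-4-methoxybenzyl)-3,4-dimethoxybenzyl alcohol
Conditions: BH3·THF, THF, 0 °C to rt; MeOH quench, aqueous work-up
Reagents that add atoms: none
Why: Borane reduces carboxylic acids rapidly through an acyloxyborane and does not touch aryl bromides, aryl methyl ethers or the diarylmethane.

Step 9
Reactants: 14 5-bromo-2-(3-bromo-4-methoxybenzyl)-3,4-dimethoxybenzyl alcohol
Product: 15 5-bromo-2-(3-bromo-4-hydroxybenzyl)-3,4-dihydroxybenzyl bromide
Conditions: BBr3 (6 equiv), CH2Cl2, −78 °C to rt; ice-water quench, used crude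
Reagents that add atoms: boron tribromide, BrB(Br)Br
Why: BBr3 cleaves aryl methyl ethers by Lewis acid complexation and bromide attack on the methyl group and at the same time converts an electron-rich benzylic alcohol into the benzylic bromide, a behaviour established for methoxylated bromobenzyl alcohols of this natural product family; the phenols are held as boron esters until the quench and the ring B positions within reach of the benzylic carbon are meta to oxygen, which should hold back Friedel–Crafts self-alkylation.

Step 10
Reactants: 15 5-bromo-2-(3-bromo-4-hydroxybenzyl)-3,4-dihydroxybenzyl bromide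
Product: 16 5-bromo-2-(3-bromo-4-hydroxybenzyl)-3,4-dihydroxybenzyl alcohol (target CNP0232913.0)
Conditions: NaHCO3 (1.1 equiv), acetone/H2O 1:1, rt
Reagents that add atoms: water, O
Why: The benzylic bromide is para to a free hydroxyl, so it ionises easily (SN1 solvolysis through a para-quinone methide or para-hydroxybenzyl cation) and water captures the cation, while NaHCO3 removes the HBr that could otherwise promote acid-catalysed self-condensation of the product.

**Compound list**

1 | 2,3-dimethoxyphenol | COc1cccc(O)c1OC | starting material
2 | 6-iodo-2,3-dimethoxyphenol | COc1ccc(I)c(O)c1OC | intermediate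
3 | 4-bromo-6-iodo-2,3-dimethoxyphenol | COc1c(Br)cc(I)c(O)c1OC | intermediate
4 | (4-bromo-6-iodo-2,3-dimethoxyphenoxy)trimethylsilane | COc1c(Br)cc(I)c(O[Si](C)(C)C)c1OC | intermediate
5 | [5-bromo-3,4-dimethoxy-2-(trimethylsilyloxy)phenyl]lithium (not isolated) | COc1c(Br)cc([Li])c(O[Si](C)(C)C)c1OC | intermediate
6 | lithium 4-bromo-2,3-dimethoxy-6-(trimethylsilyl)phenoxide (not isolated) | [Li+].[O-]c1c(OC)c(OC)c(Br)cc1[Si](C)(C)C | intermediate
7 | 4-bromo-2,3-dimethoxy-6-(trimethylsilyl)phenyl trifluoromethanesulfonate | COc1c(Br)cc([Si](C)(C)C)c(OS(=O)(=O)C(F)(F)F)c1OC | intermediate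
8 | tert-butyl isocyanide | CC(C)(C)[N+]#[C-] | starting material
9 | 3-bromo-4-methoxybenzaldehyde | COc1ccc(C=O)cc1Br | starting material
10 | 5-bromo-3,4-dimethoxybenzyne (not isolated) | COC1=C(OC)C#CC=C1Br | intermediate
11 | rac-6-bromo-3-(3-bromo-4-methoxyphenyl)-N-tert-butyl-4,5-dimethoxy-3H-isobenzofuran-1-imine (racemic at C3, C=N geometry not defined) | CC(C)(C)N=C1OC(c2ccc(OC)c(Br)c2)c2c1cc(Br)c(OC)c2OC | intermediate
12 | rac-6-bromo-3-(3-bromo-4-methoxyphenyl)-4,5-dimethoxy-3H-isobenzofuran-1-one (racemic at C3) | O=C1OC(c2ccc(OC)c(Br)c2)c2c1cc(Br)c(OC)c2OC | intermediate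
13 | 5-bromo-2-(3-bromo-4-methoxybenzyl)-3,4-dimethoxybenzoic acid | OC(=O)c1cc(Br)c(OC)c(OC)c1Cc1ccc(OC)c(Br)c1 | intermediate
14 | 5-bromo-2-(3-bromo-4-methoxybenzyl)-3,4-dimethoxybenzyl alcohol | OCc1cc(Br)c(OC)c(OC)c1Cc1ccc(OC)c(Br)c1 | intermediate
15 | 5-bromo-2-(3-bromo-4-hydroxybenzyl)-3,4-dihydroxybenzyl bromide | BrCc1cc(Br)c(O)c(O)c1Cc1ccc(O)c(Br)c1 | intermediate
16 | 5-bromo-2-(3-bromo-4-hydroxybenzyl)-3,4-dihydroxybenzyl alcohol, no stereocentre | OCc1cc(Br)c(O)c(O)c1Cc1ccc(O)c(Br)c1 | target

**Step count and risks**

Total step count: 10. Longest linear sequence: 10 steps (1 to 16).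

Steps most likely to fail:

1. Step 5. The aryl anion of the zwitterion may be protonated, or the aryne consumed by self-reaction, before the aldehyde is captured; the isocyanide may also add with eroded site selectivity on this more heavily substituted aryne. The fallback reaches the phthalide without an aryne; it sets out from aldehyde 9 and comes back to the route at phthalide 12.
   - Commercial 2-amino-3,4-dimethoxybenzoic acid would be esterified (MeOH, H2SO4, reflux) to methyl 2-amino-3,4-dimethoxybenzoate F1.
   - Bromination (NBS, DMF, 0 °C) at the only free position ortho or para to the amino group should give methyl 2-amino-5-bromo-3,4-dimethoxybenzoate F2.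
   - A Sandmeyer iodination (NaNO2, aqueous H2SO4, 0 °C, then KI) would pass through 4-bromo-2,3-dimethoxy-6-(methoxycarbonyl)benzenediazonium hydrogensulfate F3 and give methyl 5-bromo-2-iodo-3,4-dimethoxybenzoate F4.
   - Iodine–magnesium exchange with i-PrMgCl·LiCl (THF, −40 °C), which leaves aryl bromides and the ester alone, would give [4-bromo-2,3-dimethoxy-6-(methoxycarbonyl)phenyl]magnesium chloride F5.
   - Addition of F5 to 9 and warming should let the magnesium alkoxide close onto the neighbouring ester and deliver 12 directly.

2. Step 4. Bromine–lithium exchange may compete with iodine–lithium exchange, the O-to-C silyl shift may stay incomplete, or the crowded phenoxide may be triflated sluggishly. The fallback replaces the anionic silyl shift by intermolecular C-silylation and a separate triflation; it sets out from phenol 3 and comes back at silyl triflate 7.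
   - Phenol 3 would be treated with i-PrMgCl·LiCl (2.2 equiv, THF, −20 °C): the first equivalent deprotonates the hydroxyl and the second exchanges only the iodide, giving chloromagnesium 4-bromo-6-(chloromagnesio)-2,3-dimethoxyphenoxide F6.
   - Excess TMSCl (−20 °C to rt) should silylate carbon and oxygen to give [4-bromo-2,3-dimethoxy-6-(trimethylsilyl)phenoxy]trimethylsilane F7.
   - K2CO3 in MeOH removes the O-silyl group to give 4-bromo-2,3-dimethoxy-6-(trimethylsilyl)phenol F8.
   - Tf2O and pyridine in CH2Cl2 at 0 °C convert F8 into 7.

3. Step 1. The iodination may show poor site selectivity between C6 and C4, or run on to the diiodide. The fallback fixes the position by directed ortho-metalation; it sets out from phenol 1 and comes back at iodophenol 2.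
   - Phenol 1 would be protected (MOMCl, i-Pr2NEt, CH2Cl2) as 1,2-dimethoxy-3-(methoxymethoxy)benzene F6... this compound is labelled F9 below: 1,2-dimethoxy-3-(methoxymethoxy)benzene F9.
   - n-BuLi (THF, 0 °C) should lithiate the only free position next to the methoxymethoxy group, the stronger director, giving [3,4-dimethoxy-2-(methoxymethoxy)phenyl]lithium F10.
   - Iodine would convert F10 into 1-iodo-3,4-dimethoxy-2-(methoxymethoxy)benzene F11.
   - HCl in MeOH at rt removes the acetal and gives 2.

**Further compounds**

F1 | step 5 | methyl 2-amino-3,4-dimethoxybenzoate | COC(=O)c1ccc(OC)c(OC)c1N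
F2 | step 5 | methyl 2-amino-5-bromo-3,4-dimethoxybenzoate | COC(=O)c1cc(Br)c(OC)c(OC)c1N
F3 | step 5 | 4-bromo-2,3-dimethoxy-6-(methoxycarbonyl)benzenediazonium hydrogensulfate | COC(=O)c1cc(Br)c(OC)c(OC)c1[N+]#N.OS(=O)(=O)[O-]
F4 | step 5 | methyl 5-bromo-2-iodo-3,4-dimethoxybenzoate | COC(=O)c1cc(Br)c(OC)c(OC)c1I
F5 | step 5 | [4-bromo-2,3-dimethoxy-6-(methoxycarbonyl)phenyl]magnesium chloride | COC(=O)c1cc(Br)c(OC)c(OC)c1[Mg]Cl
F6 | step 4 | chloromagnesium 4-bromo-6-(chloromagnesio)-2,3-dimethoxyphenoxide | COc1c(Br)cc([Mg]Cl)c(O[Mg]Cl)c1OC
F7 | step 4 | [4-bromo-2,3-dimethoxy-6-(trimethylsilyl)phenoxy]trimethylsilane | COc1c(Br)cc([Si](C)(C)C)c(O[Si](C)(C)C)c1OC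
F8 | step 4 | 4-bromo-2,3-dimethoxy-6-(trimethylsilyl)phenol | COc1c(Br)cc([Si](C)(C)C)c(O)c1OC
F9 | step 1 | 1,2-dimethoxy-3-(methoxymethoxy)benzene | COCOc1cccc(OC)c1OC
F10 | step 1 | [3,4-dimethoxy-2-(methoxymethoxy)phenyl]lithium | COCOc1c([Li])ccc(OC)c1OC
F11 | step 1 | 1-iodo-3,4-dimethoxy-2-(methoxymethoxy)benzene | COCOc1c(I)ccc(OC)c1OC
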